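**Retrosynthetic overview**
1. γ-Lactone (formed last): C12 and C11 come from a C7 isopropenyl group; hydroboration sets C11 and oxidative lactonisation closes onto the C6 hydroxyl.
2. Ten-membered ring: C6–C7 by intramolecular Nozaki–Hiyama allylation of a (Z)-enal by its own allylic chloride. The chloride terminus is turned into a nucleophilic allylchromium (a masked propionate homoenolate), so two electrophilic carbons are joined; anti addition gives the 6,7-trans relationship.
3. Acyclic precursor: Z C1=C10 by silicon-tethered RCM (temporary eight-membered silaketal) of two halves; C3 and C9 from two Brown allylations; C7=C11–C12 by cross-metathesis.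
4. Z C4=C5 is taken from the ring of 3-methylfuran-2(5H)-one.
5. Ring order: temporary silaketal ring (made, then opened) → carbocycle → lactone.

Assumption: ring carbons carry germacrane numbers (C1–C10 ring, C11–C13 side chain, C14 on C10, C15 on C4), the target is (3S,6S,7S,9R,11R,1(10)Z,4Z), and metal alkoxides that are only hydrolysed on work-up are not numbered.

Step 1
Reactants: 1 3-methylfuran-2(5H)-one
Product: 2 3-methyl-2,5-dihydrofuran-2-ol (lactol form of (Z)-4-hydroxy-2-methylbut-2-enal)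
Conditions: iBu2AlH (1.05 equiv), CH2Cl2, −78 °C; aq. KNaC4H4O6 work-up; used crude
Reagents that add atoms: none
Why: Partial reduction of the butenolide with iBu2AlH at −78 °C stops at the lactol and keeps the ring-enforced Z olefin that becomes C4=C5.

Step 2
Reactants: 2 3-methyl-2,5-dihydrofuran-2-ol
Product: 3 (2Z,4S)-3-methylhepta-2,6-diene-1,4-diol
Conditions: (−)-Ipc2B(allyl) (2.2 equiv, from (−)-Ipc2BOMe and allylMgBr), Et2O, −78 °C → rt; then NaOH, H2O2
Reagents that add atoms: (−)-B-allyldiisopinocampheylborane, C=CCB([C@@H]1C[C@@H]2C[C@H]([C@H]1C)C2(C)C)[C@@H]1C[C@@H]2C[C@H]([C@H]1C)C2(C)C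
Why: Brown allylboration of the open hydroxy-enal form through a closed six-membered transition state, in which the (−)-Ipc ligands deliver allyl to the face that gives the 4S carbinol (C3 of the target), the first equivalent of borane being spent on the free hydroxyl.

Step 3
Reactants: 3 (2Z,4S)-3-methylhepta-2,6-diene-1,4-diol
Product: 4 (4S,5Z)-7-[(tert-butyldiphenylsilyl)oxy]-5-methylhepta-1,5-dien-4-ol
Conditions: TBDPSCl (1.05 equiv), imidazole, CH2Cl2, −20 °C
Reagents that add atoms: tert-butyl(chloro)diphenylsilane, CC(C)(C)[Si](Cl)(c1ccccc1)c1ccccc1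
Why: Selective silylation of the primary allylic hydroxyl over the hindered secondary one masks C6–OH for the tether chemistry.

Step 4
Reactants: 5 2-methylprop-2-enal
Product: 6 (3R)-2-methylhexa-1,5-dien-3-ol
Conditions: (+)-Ipc2B(allyl) (1.1 equiv), Et2O, −78 °C; then NaOH, H2O2
Reagents that add atoms: (+)-B-allyldiisopinocampheylborane, C=CCB([C@H]1C[C@H]2C[C@@H]([C@@H]1C)C2(C)C)[C@H]1C[C@H]2C[C@@H]([C@@H]1C)C2(C)C
Why: Brown allylboration with the enantiomeric reagent sets the 3R carbinol (C9 of the target) by reagent control.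

Step 5
Reactants: 6 (3R)-2-methylhexa-1,5-dien-3-ol
Product: 7 (3R,5E)-7-chloro-2,6-dimethylhepta-1,5-dien-3-ol (E major; the E/Z mixture is carried on)
Conditions: 3-chloro-2-methylprop-1-ene (10 equiv), second-generation Hoveyda–Grubbs catalyst (5 mol %), CH2Cl2, 40 °C
Reagents that add atoms: 3-chloro-2-methylprop-1-ene, C=C(C)CCl
Why: Olefin cross-metathesis of the monosubstituted vinyl group with excess methallyl chloride installs the C7=C11–C12 allylic chloride while the hindered isopropenyl group stays inert, and the geometry of this olefin is not used later.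

Step 6
Reactants: 7 (3R,5E)-7-chloro-2,6-dimethylhepta-1,5-dien-3-ol; 4 (4S,5Z)-7-[(tert-butyldiphenylsilyl)oxy]-5-methylhepta-1,5-dien-4-ol
Product: 9 mixed di(propan-2-yl)silylene bis-ether linking O–C9 of 7 to O–C3 of 4, via chlorosilane 8 (not isolated)
Conditions: 7, iPr2SiCl2 (3 equiv), imidazole, CH2Cl2, 0 °C, excess silane removed in vacuo; then 4, imidazole, DMF, rt
Reagents that add atoms: dichlorodi(propan-2-yl)silane, CC(C)[Si](Cl)(Cl)C(C)C
Why: Sequential silylation (temporary silicon tether) joins the two secondary alcohols so that the vinyl and isopropenyl groups sit in one molecule.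

Step 7
Reactants: 9 mixed di(propan-2-yl)silylene bis-ether
Product: 10 eight-membered cyclic silaketal (1,3-dioxa-2-silacyclooct-5-ene) containing the Z C1=C10 olefin
Conditions: second-generation Hoveyda–Grubbs catalyst (10 mol %), toluene (0.005 M), 80 °C
Reagents that add atoms: none
Why: Silicon-tethered ring-closing metathesis of the vinyl and isopropenyl groups forms the trisubstituted C1=C10 olefin inside an eight-membered ring, which can only hold the Z geometry.

Step 8
Reactants: 10 eight-membered cyclic silaketal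
Product: 11 (2Z,4S,6Z,8R,10E)-1-[(tert-butyldiphenylsilyl)oxy]-12-chloro-3,7,11-trimethyldodeca-2,6,10-triene-4,8-diol
Conditions: PPTS (cat.), MeOH, 0 °C → rt
Reagents that add atoms: none
Why: Acid-catalysed methanolysis cleaves the labile dialkoxysilane while the primary TBDPS ether, the allylic chloride and both carbinol centres are untouched.

Step 9
Reactants: 11 the 4,8-diol
Product: 12 (2Z,4S,6Z,8R,10E)-1-[(tert-butyldiphenylsilyl)oxy]-12-chloro-3,7,11-trimethyldodeca-2,6,10-triene-4,8-diyl diacetate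
Conditions: Ac2O, pyridine, DMAP (cat.), CH2Cl2, 0 °C → rt
Reagents that add atoms: acetic anhydride, CC(=O)OC(C)=O
Why: DMAP-catalysed acylation installs the two acetates of the target on C3 and C9 with retention at both centres.

Step 10
Reactants: 12 the silyl ether diacetate
Product: 13 (2Z,4S,6Z,8R,10E)-12-chloro-1-hydroxy-3,7,11-trimethyldodeca-2,6,10-triene-4,8-diyl diacetate
Conditions: HF·pyridine, THF, 0 °C → rt
Reagents that add atoms: none
Why: Fluoride cleavage of the primary TBDPS ether under non-basic conditions leaves the acetates and the allylic chloride intact.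

Step 11
Reactants: 13 the primary allylic alcohol
Product: 14 (2Z,4S,6Z,8R,10E)-12-chloro-3,7,11-trimethyl-1-oxododeca-2,6,10-triene-4,8-diyl diacetate
Conditions: MnO2 (20 equiv), CH2Cl2, rt; used directly
Reagents that add atoms: none
Why: MnO2 oxidises only the primary allylic alcohol under neutral conditions that preserve the Z enal and the γ-acetate.

Step 12
Reactants: 14 the (Z)-enal allylic chloride
Product: 16 (3S,6R,7S,9R,1(10)Z,4Z)-6-hydroxygermacra-1(10),4,11(12)-triene-3,9-diyl diacetate, via allylchromium dichloride 15 (not isolated)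
Conditions: CrCl2 (6 equiv), LiI (10 mol %), THF, rt, syringe-pump addition (final 0.003 M)
Reagents that add atoms: none
Why: Intramolecular Nozaki–Hiyama allylation, in which two-electron reduction turns the electrophilic allylic chloride into nucleophilic allylchromium 15 (a propionate homoenolate equivalent once C12 is oxidised) whose γ-carbon C7 adds to the aldehyde carbon C6 through a chair-like transition state that gives the anti (6,7-trans) adduct, the face being set by the resident C3 and C9 centres.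

Step 13
Reactants: 16 the ten-membered homoallylic alcohol
Product: 18 (3S,6S,7S,9R,11R,1(10)Z,4Z)-6,12-dihydroxygermacra-1(10),4-diene-3,9-diyl diacetate, via bis(9-BBN) adduct 17 (not isolated)
Conditions: 9-BBN (2.5 equiv), THF, 0 °C → rt; then H2O2, aq. NaH2PO4/Na2HPO4 (pH 7), 0 °C
Reagents that add atoms: hydrogen peroxide, OO
Why: Hydroboration–oxidation in which bulky 9-BBN attacks only the 1,1-disubstituted olefin, anti-Markovnikov and from the face away from the C6 branch in the conformer with C7–H eclipsing the olefin (acyclic 1,2-induction), which places the C11 methyl cis to C8 (11R).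

Step 14
Reactants: 18 the 6,12-diol
Product: 20 (3S,6S,7S,9R,11R,1(10)Z,4Z)-3,9-diacetoxygermacra-1(10),4-dien-12,6-olide, via lactol 19 (not isolated)
Conditions: TEMPO (0.2 equiv), PhI(OAc)2 (2.5 equiv), CH2Cl2, rt
Reagents that add atoms: none
Why: TEMPO/PhI(OAc)2 oxidative lactonisation is selective for the primary alcohol, the aldehyde being trapped by the C6 hydroxyl as lactol 19 and oxidised on to the trans-fused γ-lactone.

**Compound list**
1 | 3-methylfuran-2(5H)-one | CC1=CCOC1=O | starting material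
2 | 3-methyl-2,5-dihydrofuran-2-ol | CC1=CCOC1O | intermediate
3 | (2Z,4S)-3-methylhepta-2,6-diene-1,4-diol | OC/C=C(/C)[C@@H](O)CC=C | intermediate
4 | (4S,5Z)-7-[(tert-butyldiphenylsilyl)oxy]-5-methylhepta-1,5-dien-4-ol | CC(C)(C)[Si](OC/C=C(/C)[C@@H](O)CC=C)(c1ccccc1)c1ccccc1 | intermediate
5 | 2-methylprop-2-enal (methacrolein) | CC(=C)C=O | starting material
6 | (3R)-2-methylhexa-1,5-dien-3-ol | C=C(C)[C@H](O)CC=C | intermediate
7 | (3R,5E)-7-chloro-2,6-dimethylhepta-1,5-dien-3-ol (E isomer drawn) | C=C(C)[C@H](O)C/C=C(\C)CCl | intermediate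
8 | chloro{[(3R,5E)-7-chloro-2,6-dimethylhepta-1,5-dien-3-yl]oxy}di(propan-2-yl)silane | C=C(C)[C@H](O[Si](Cl)(C(C)C)C(C)C)C/C=C(\C)CCl | intermediate (not isolated)
9 | {[(3R,5E)-7-chloro-2,6-dimethylhepta-1,5-dien-3-yl]oxy}{[(4S,5Z)-7-[(tert-butyldiphenylsilyl)oxy]-5-methylhepta-1,5-dien-4-yl]oxy}di(propan-2-yl)silane | C=C(C)[C@H](O[Si](C(C)C)(C(C)C)O[C@@H](CC=C)/C(C)=C\CO[Si](c1ccccc1)(c1ccccc1)C(C)(C)C)C/C=C(\C)CCl | intermediate
10 | (4R,8S,5Z)-4-[(2E)-4-chloro-3-methylbut-2-enyl]-8-[(2Z)-4-(tert-butyldiphenylsilyloxy)but-2-en-2-yl]-5-methyl-2,2-di(propan-2-yl)-1,3-dioxa-2-silacyclooct-5-ene | CC(C)[Si]1(C(C)C)O[C@H](C/C=C(\C)CCl)/C(C)=C\C[C@@H](/C(C)=C\CO[Si](c2ccccc2)(c2ccccc2)C(C)(C)C)O1 | intermediate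
11 | (2Z,4S,6Z,8R,10E)-1-[(tert-butyldiphenylsilyl)oxy]-12-chloro-3,7,11-trimethyldodeca-2,6,10-triene-4,8-diol | ClC/C(C)=C/C[C@@H](O)/C(C)=C\C[C@H](O)/C(C)=C\CO[Si](c1ccccc1)(c1ccccc1)C(C)(C)C | intermediate
12 | (2Z,4S,6Z,8R,10E)-1-[(tert-butyldiphenylsilyl)oxy]-12-chloro-3,7,11-trimethyldodeca-2,6,10-triene-4,8-diyl diacetate | ClC/C(C)=C/C[C@@H](OC(C)=O)/C(C)=C\C[C@H](OC(C)=O)/C(C)=C\CO[Si](c1ccccc1)(c1ccccc1)C(C)(C)C | intermediate
13 | (2Z,4S,6Z,8R,10E)-12-chloro-1-hydroxy-3,7,11-trimethyldodeca-2,6,10-triene-4,8-diyl diacetate | ClC/C(C)=C/C[C@@H](OC(C)=O)/C(C)=C\C[C@H](OC(C)=O)/C(C)=C\CO | intermediate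
14 | (2Z,4S,6Z,8R,10E)-12-chloro-3,7,11-trimethyl-1-oxododeca-2,6,10-triene-4,8-diyl diacetate | ClC/C(C)=C/C[C@@H](OC(C)=O)/C(C)=C\C[C@H](OC(C)=O)/C(C)=C\C=O | intermediate
15 | allylchromium dichloride formed from 14 at C12 (σ-allyl form, THF ligands omitted) | Cl[Cr](Cl)C/C(C)=C/C[C@@H](OC(C)=O)/C(C)=C\C[C@H](OC(C)=O)/C(C)=C\C=O | intermediate (not isolated)
16 | (3S,6R,7S,9R,1(10)Z,4Z)-6-hydroxygermacra-1(10),4,11(12)-triene-3,9-diyl diacetate (OH and isopropenyl anti; 6R only by CIP rank, same spatial arrangement as 6S in 20) | CC(=O)O[C@H]1C/C=C(/C)[C@H](OC(C)=O)C[C@@H](C(C)=C)[C@H](O)/C=C\1C | intermediate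
17 | bis(9-borabicyclo[3.3.1]nonan-9-yl) adduct of 16 (B on C12 and on O6) | CC(=O)O[C@H]1C/C=C(/C)[C@H](OC(C)=O)C[C@@H]([C@@H](C)CB2C3CCCC2CCC3)[C@H](OB2C3CCCC2CCC3)/C=C\1C | intermediate (not isolated)
18 | (3S,6S,7S,9R,11R,1(10)Z,4Z)-6,12-dihydroxygermacra-1(10),4-diene-3,9-diyl diacetate | CC(=O)O[C@H]1C/C=C(/C)[C@H](OC(C)=O)C[C@@H]([C@@H](C)CO)[C@H](O)/C=C\1C | intermediate
19 | (3S,6S,7S,9R,11R)-12-hydroxy-6,12-epoxygermacra-1(10),4-diene-3,9-diyl diacetate (lactol, both anomers) | CC(=O)O[C@H]1C/C=C(/C)[C@H](OC(C)=O)C[C@@H]2[C@@H](/C=C\1C)OC(O)[C@@H]2C | intermediate (not isolated)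
20 | (3S,6S,7S,9R,11R,1(10)Z,4Z)-3,9-diacetoxygermacra-1(10),4-dien-12,6-olide | CC(=O)O[C@H]1C/C=C(/C)[C@H](OC(C)=O)C[C@@H]2[C@@H](/C=C\1C)OC(=O)[C@@H]2C | target

**Totals and risks**
Total steps: 14. Longest linear sequence: 12 steps (1 → 20 through steps 1–3 and 6–14).

Risk at step 7. RCM to an eight-membered ring with a trisubstituted olefin may be slow or give oligomers. The fallback sets out from 4 and 7 and comes back at 16; it drops the tether, joins the halves at C6–C7 first and closes the carbocycle by RCM.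
- Acetylation of 4 gives (4S,5Z)-7-[(tert-butyldiphenylsilyl)oxy]-5-methylhepta-1,5-dien-4-yl acetate F1.
- HF·pyridine gives (4S,5Z)-7-hydroxy-5-methylhepta-1,5-dien-4-yl acetate F2.
- MnO2 gives (4S,5Z)-5-methyl-7-oxohepta-1,5-dien-4-yl acetate F3.
- Acetylation of 7 gives (3R,5E)-7-chloro-2,6-dimethylhepta-1,5-dien-3-yl acetate F4.
- Intermolecular Nozaki–Hiyama allylation of F3 with F4 (CrCl2, chiral oxazoline–sulfonamide ligand for reagent control of the face) gives the anti adduct (4S,5Z,7R,8S,10R)-7-hydroxy-5,11-dimethyl-8-(prop-1-en-2-yl)dodeca-1,5,11-triene-4,10-diyl diacetate F5.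
- RCM of the vinyl and isopropenyl groups of F5 at high dilution, where the ten-membered ring enforces Z, gives 16.

Risk at step 12. The ten-membered closure may suffer from oligomerisation, and the face of the enal taken relative to C3/C9 rests on substrate control only. The fallback sets out from 11 and comes back at 20; it replaces ring closure by ring contraction.
- HF·pyridine on 11 gives (2Z,4S,6Z,8R,10E)-12-chloro-3,7,11-trimethyldodeca-2,6,10-triene-1,4,8-triol F6.
- NaH in THF at high dilution closes the easier 13-membered bis-allylic ether (3E,6R,7Z,10S,11Z)-3,7,11-trimethyl-1-oxacyclotrideca-3,7,11-triene-6,10-diol F7.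
- Excess nBuLi (THF, −78 → 0 °C) forms the dialkoxide and then the α-oxyallyl carbanion at C6, which attacks C7 in a [2,3]-Wittig ring contraction (E olefin → anti) to give (3S,6R,7S,9R,1(10)Z,4Z)-germacra-1(10),4,11(12)-triene-3,6,9-triol F8.
- 9-BBN then H2O2 gives (3S,6S,7S,9R,11R,1(10)Z,4Z)-germacra-1(10),4-diene-3,6,9,12-tetraol F9.
- TEMPO/PhI(OAc)2 gives (3S,6S,7S,9R,11R,1(10)Z,4Z)-3,9-dihydroxygermacra-1(10),4-dien-12,6-olide F10.
- Ac2O/pyridine gives 20.

Risk at step 13. The sense of 1,2-induction at C11 is predicted from an acyclic model and may be low or reversed in the macrocycle. The fallback sets out from 16 and comes back at 18; it uses rhodium-catalysed hydroboration, which runs by a different mechanism and is known to give the opposite sense of induction to 9-BBN next to a stereocentre.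
- Catecholborane with RhCl(PPh3)3 in THF gives (3S,6S,7S,9R,11S)-12-(1,3,2-benzodioxaborol-2-yl)-6-hydroxygermacra-1(10),4-diene-3,9-diyl diacetate F11.
- Buffered H2O2 oxidation gives 18.

Further compounds
F1 | step 7 | (4S,5Z)-7-[(tert-butyldiphenylsilyl)oxy]-5-methylhepta-1,5-dien-4-yl acetate | CC(=O)O[C@@H](CC=C)/C(C)=C\CO[Si](c1ccccc1)(c1ccccc1)C(C)(C)C
F2 | step 7 | (4S,5Z)-7-hydroxy-5-methylhepta-1,5-dien-4-yl acetate | CC(=O)O[C@@H](CC=C)/C(C)=C\CO
F3 | step 7 | (4S,5Z)-5-methyl-7-oxohepta-1,5-dien-4-yl acetate | CC(=O)O[C@@H](CC=C)/C(C)=C\C=O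
F4 | step 7 | (3R,5E)-7-chloro-2,6-dimethylhepta-1,5-dien-3-yl acetate | C=C(C)[C@H](OC(C)=O)C/C=C(\C)CCl
F5 | step 7 | (4S,5Z,7R,8S,10R)-7-hydroxy-5,11-dimethyl-8-(prop-1-en-2-yl)dodeca-1,5,11-triene-4,10-diyl diacetate | C=CC[C@H](OC(C)=O)/C(C)=C\[C@@H](O)[C@H](C(C)=C)C[C@@H](OC(C)=O)C(C)=C
F6 | step 12 | (2Z,4S,6Z,8R,10E)-12-chloro-3,7,11-trimethyldodeca-2,6,10-triene-1,4,8-triol | ClC/C(C)=C/C[C@@H](O)/C(C)=C\C[C@H](O)/C(C)=C\CO
F7 | step 12 | (3E,6R,7Z,10S,11Z)-3,7,11-trimethyl-1-oxacyclotrideca-3,7,11-triene-6,10-diol | O1C/C=C(/C)[C@@H](O)C/C=C(/C)[C@H](O)C/C=C(\C)C1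
F8 | step 12 | (3S,6R,7S,9R,1(10)Z,4Z)-germacra-1(10),4,11(12)-triene-3,6,9-triol | O[C@H]1C/C=C(/C)[C@H](O)C[C@@H](C(C)=C)[C@H](O)/C=C\1C
F9 | step 12 | (3S,6S,7S,9R,11R,1(10)Z,4Z)-germacra-1(10),4-diene-3,6,9,12-tetraol | O[C@H]1C/C=C(/C)[C@H](O)C[C@@H]([C@@H](C)CO)[C@H](O)/C=C\1C
F10 | step 12 | (3S,6S,7S,9R,11R,1(10)Z,4Z)-3,9-dihydroxygermacra-1(10),4-dien-12,6-olide | O[C@H]1C/C=C(/C)[C@H](O)C[C@@H]2[C@@H](/C=C\1C)OC(=O)[C@@H]2C
F11 | step 13 | (3S,6S,7S,9R,11S)-12-(1,3,2-benzodioxaborol-2-yl)-6-hydroxygermacra-1(10),4-diene-3,9-diyl diacetate | CC(=O)O[C@H]1C/C=C(/C)[C@H](OC(C)=O)C[C@@H]([C@@H](C)CB2Oc3ccccc3O2)[C@H](O)/C=C\1C
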